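**Assumption: natural (R)-(−)-piperitone of high enantiomeric purity and magnolol are bought; "allyl" means prop-2-en-1-yl.**

## Retrosynthetic overview

1. Bought: magnolol 1 brings both benzene rings, both allyl groups and both hydroxyls; (R)-(−)-piperitone 2 brings the cyclohexene ring and the isopropyl-bearing stereocentre. No ring is built, so no order of ring formation arises.
2. From 2: trans-piperitol 3 by substrate-controlled reduction, then its methyl carbonate 4.
3. C–O disconnection: tertiary allyl aryl ether 5 from 4 and 1 by palladium-catalysed allylic etherification with net retention.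
4. Key disconnection: the aryl–C(sp3) bond of the target, made last by [3,3] aromatic Claisen rearrangement of 5 through dienone 6 to target 7, with suprafacial 1,3-transfer of chirality.

## Route

**Step 1**
Reactants: 2 (R)-(−)-piperitone [(6R)-3-methyl-6-(propan-2-yl)cyclohex-2-en-1-one]
Product: 3 trans-piperitol [(1R,6R)-3-methyl-6-(propan-2-yl)cyclohex-2-en-1-ol]
Conditions: LiAlH4 (0.6 equiv), Et2O, −78 → 0 °C; aq. NaOH work-up; SiO2 chromatography to remove the minor cis alcohol
Reagents that add atoms: none
Why: Carbonyl 1,2-reduction of the β,β-disubstituted enone by a small hydride goes by axial attack and is expected to put the new hydroxyl trans to the pseudo-equatorial isopropyl group (about 3:1), so the carbinol centre is set by the bought stereocentre.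

**Step 2**
Reactants: 3 trans-piperitol
Product: 4 methyl (1R,6R)-3-methyl-6-(propan-2-yl)cyclohex-2-en-1-yl carbonate
Conditions: ClCO2Me (1.5 equiv), pyridine, DMAP (cat.), CH2Cl2, 0 °C → rt
Reagents that add atoms: methyl chloroformate, COC(=O)Cl
Why: O-acylation (carbonate formation) of the secondary allylic alcohol gives a leaving group that zerovalent palladium ionises under neutral conditions, and no stereocentre is touched.

**Step 3**
Reactants: 4 methyl trans-piperityl carbonate; 1 magnolol (5,5'-diallylbiphenyl-2,2'-diol, 3 equiv)
Product: 5 5,5'-diallyl-2'-{[(1S,4R)-1-methyl-4-(propan-2-yl)cyclohex-2-en-1-yl]oxy}biphenyl-2-ol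
Conditions: Pd(PPh3)4 (5 mol %), THF, 0 °C → rt, stopped when 4 is consumed; excess 1 recovered
Reagents that add atoms: none
Why: In this Tsuji–Trost allylic etherification zerovalent palladium ionises the carbonate with inversion, and the phenoxide then attacks, again with inversion, the methyl-bearing allyl terminus (the more cationic one and the one remote from the isopropyl group), so the ether oxygen ends on the face the carbonate left (net retention, trans to isopropyl), while the excess of 1 keeps the reaction at the mono-ether.

**Step 4**
Reactants: 5 tertiary allyl aryl ether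
Product: 7 the target 5,5'-diallyl-3-[(1R,6R)-3-methyl-6-(propan-2-yl)cyclohex-2-en-1-yl]biphenyl-2,2'-diol, via ortho-dienone 6 (not isolated)
Conditions: Eu(fod)3 (10 mol %; fod = 6,6,7,7,8,8,8-heptafluoro-2,2-dimethyloctane-3,5-dionate), CHCl3, 50 °C
Reagents that add atoms: none
Why: In this aromatic Claisen ([3,3]-sigmatropic) rearrangement the allyl unit passes suprafacially from oxygen to the only free ortho carbon, so the aryl group arrives at the ring carbon next to the isopropyl centre on the face the oxygen occupied (trans to isopropyl, R), and dienone 6 then tautomerises to the phenol.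

## Compound list

1 | magnolol, 5,5'-diallylbiphenyl-2,2'-diol | C=CCc1ccc(O)c(-c2cc(CC=C)ccc2O)c1 | starting material
2 | (R)-(−)-piperitone, (6R)-3-methyl-6-(propan-2-yl)cyclohex-2-en-1-one | O=C1C=C(C)CC[C@@H]1C(C)C | starting material
3 | trans-piperitol, (1R,6R)-3-methyl-6-(propan-2-yl)cyclohex-2-en-1-ol (OH and isopropyl on opposite faces) | O[C@H]1C=C(C)CC[C@@H]1C(C)C | intermediate
4 | methyl (1R,6R)-3-methyl-6-(propan-2-yl)cyclohex-2-en-1-yl carbonate | COC(=O)O[C@H]1C=C(C)CC[C@@H]1C(C)C | intermediate
5 | 5,5'-diallyl-2'-{[(1S,4R)-1-methyl-4-(propan-2-yl)cyclohex-2-en-1-yl]oxy}biphenyl-2-ol (ether oxygen and isopropyl on opposite faces) | C=CCc1ccc(O)c(-c2cc(CC=C)ccc2O[C@]3(C)C=C[C@@H](C(C)C)CC3)c1 | intermediate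
6 | 4-allyl-2-(5-allyl-2-hydroxyphenyl)-6-[(1R,6R)-3-methyl-6-(propan-2-yl)cyclohex-2-en-1-yl]cyclohexa-2,4-dien-1-one (ring sp3 centre transient, lost on enolisation, left unassigned) | O=C1C(-c2cc(CC=C)ccc2O)=CC(CC=C)=CC1[C@H]3C=C(C)CC[C@@H]3C(C)C | intermediate
7 | 5,5'-diallyl-3-[(1R,6R)-3-methyl-6-(propan-2-yl)cyclohex-2-en-1-yl]biphenyl-2,2'-diol | C=CCc1ccc(O)c(-c2cc(CC=C)cc([C@H]3C=C(C)CC[C@@H]3C(C)C)c2O)c1 | target

## Step count and risks

Total steps: 4. Longest linear sequence: 4 (2 → 3 → 4 → 5 → 7).

**Steps most likely to fail**

- **Step 3 (most at risk).** The phenoxide may attack the other allyl terminus and give the secondary piperityl ether, which is useless for the rearrangement. The tertiary ether may also re-ionise on palladium or lose magnolol to give p-menthadienes. The face of ionisation next to the isopropyl group is hindered as well. Fallback: give up the ether and join the halves by cationic ortho-allylation. Setting out from alcohol 3, treat it with 1 (3 equiv) and p-TsOH·H2O (10 mol %) in CH2Cl2 at 0 °C → rt. The allyl cation from 3 is attacked by the only free ortho carbon of 1 (the para position carries the allyl group) on the face away from the isopropyl group, and the route is rejoined directly at 7. This fallback makes no new compound (entry F0).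

- **Step 4.** The Lewis acid and the neighbouring free phenol may ionise the tertiary ether, leading to loss of magnolol by elimination or to stereochemical leakage through an ion pair. Fallback: setting out from 5, cap the free phenol (Ac2O, pyridine, DMAP, CH2Cl2, 0 °C) to give ether acetate F3. Rearrange it purely thermally without any acid (PhNEt2, 130 °C) to target monoacetate F4; acetyl migration between the two phenol oxygens is harmless. Then cleave the ester (K2CO3, MeOH, rt) and come back to the route at 7.

- **Step 1.** The trans:cis ratio may be poor, and the stereocentre α to the ketone can erode if the reduction is run warm or basic. Fallback: setting out from 2, LiBH(s-Bu)3 in THF at −78 °C attacks the carbonyl from the face away from the isopropyl group and gives cis-piperitol F1. Mitsunobu esterification (PPh3, DIAD, 4-nitrobenzoic acid, THF, 0 °C) inverts the carbinol centre to trans-piperityl 4-nitrobenzoate F2, a crystalline ester that can be recrystallised to raise the enantiomeric purity. F2 then takes the place of carbonate 4 in the coupling with 1 (Pd(PPh3)4, K2CO3, THF, rt), and the route is rejoined at 5.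

## Further compounds

F1 | step 1 | cis-piperitol, (1S,6R)-3-methyl-6-(propan-2-yl)cyclohex-2-en-1-ol | O[C@@H]1C=C(C)CC[C@@H]1C(C)C
F2 | step 1 | trans-piperityl 4-nitrobenzoate, (1R,6R)-3-methyl-6-(propan-2-yl)cyclohex-2-en-1-yl 4-nitrobenzoate | O=C(O[C@H]1C=C(C)CC[C@@H]1C(C)C)c1ccc(cc1)[N+](=O)[O-]
F0 | step 3 | none | none
F3 | step 4 | ether acetate, 5,5'-diallyl-2'-{[(1S,4R)-1-methyl-4-(propan-2-yl)cyclohex-2-en-1-yl]oxy}biphenyl-2-yl acetate | CC(=O)Oc1ccc(CC=C)cc1-c1cc(CC=C)ccc1O[C@]2(C)C=C[C@@H](C(C)C)CC2
F4 | step 4 | target monoacetate, 5,5'-diallyl-2'-hydroxy-3'-[(1R,6R)-3-methyl-6-(propan-2-yl)cyclohex-2-en-1-yl]biphenyl-2-yl acetate | CC(=O)Oc1ccc(CC=C)cc1-c1cc(CC=C)cc([C@H]2C=C(C)CC[C@@H]2C(C)C)c1O
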